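**The question.** Grey was the blue charge left for 120 h instead of 30 h.

in all of them: added ligand 1.1 mM
- Thursday's: left-handed substrate 0.10 M; right-handed substrate 0.10 M; solid reagent 0.22 M; free catalyst 1 mM; racemization catalyst 2.1 mM; run made earlier
- Saturday's: left-handed substrate 0.10 M; right-handed substrate 0.10 M; solid reagent 0.22 M; free catalyst 1 mM; racemization catalyst 4.7 mM; run made earlier
- Tuesday's: left-handed substrate 0.15 M; right-handed substrate 0.15 M; solid reagent 0.22 M; free catalyst 1 mM; racemization catalyst 3.1 mM; run made earlier
- blue: left-handed substrate 0.10 M; right-handed substrate 0.10 M; solid reagent 0.220 M; free catalyst 1.0 mM; racemization catalyst 3.1 mM; time 30 h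
- grey: left-handed substrate 0.10 M; right-handed substrate 0.10 M; solid reagent 0.220 M; free catalyst 1.0 mM; racemization catalyst 3.1 mM; time 120 h

| run | time / h | left-handed product / % | right-handed product / % | left-handed substrate / % |
|---|---|---|---|---|
| Thursday's | 2.50 | 1.6 | 0 | 51.5 |
| Thursday's | 4.00 | 1.2 | 0 | 45.9 |
| Thursday's | 6.00 | 2.8 | 0.7 | 46.7 |
| Thursday's | 10.0 | 5.0 | 0 | 45.5 |
| Thursday's | 20.0 | 12.9 | 0 | 38.4 |
| Thursday's | 30.0 | 18.9 | 1.4 | 31.3 |
| Saturday's | 5.00 | 2.4 | 0 | 47.6 |
| Saturday's | 10.0 | 6.7 | 0.4 | 45.0 |
| Saturday's | 15.0 | 9.2 | 0.5 | 42.1 |
| Saturday's | 20.0 | 12.9 | 1.4 | 37.7 |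
| Saturday's | 25.0 | 16.0 | 1.2 | 36.0 |
| Saturday's | 30.0 | 19.9 | 1.3 | 35.3 |
| Tuesday's | 2.50 | 1.2 | 0 | 49.6 |
| Tuesday's | 8.00 | 4.8 | 0 | 47.3 |
| Tuesday's | 15.0 | 8.5 | 0.4 | 41.5 |
| Tuesday's | 20.0 | 12.1 | 1.0 | 40.3 |
| Tuesday's | 30.0 | 19.7 | 0.6 | 33.4 |

(each reading ± 1 percentage point)

- free catalyst is single-handed; left-handed substrate and right-handed substrate are mirror images of each other, charged as a racemate, each of them at the stated concentration
- solid reagent is a solid; its amount is given per volume of the solution
- the numbers in the tables scatter with a standard deviation of 1 percentage point
- at the start none of the solid reagent is in solution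
- an excess is the difference of the two amounts in percent of their sum
- an excess is below zero if the other one leads

- which of the two ends with the higher excess of left-handed product over right-handed product in the product ("neither" if they lie within 2 percentage points) (blue / grey / neither)
- excess of left-handed product over right-handed product in the product at the end, blue
- excess of left-handed product over right-handed product in the product at the end, grey

**Rate order.** Tuesday's run, at 0.15 M of each substrate, gave 19.7 % left-handed product by 30.0 h, and Thursday's, at 0.10 M, gave 18.9 %. Percentages equal within the scatter, although the racemization catalyst differed too, pointed to first order in substrate, so I treated the flask as pseudo-first-order in c(left-handed substrate). The last readings of left-handed product in the earlier runs, each at 30 h, average 19.5 %, which gave me a working constant 0.0165 h⁻¹, a reading with its scatter.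

**Turned round.** What had to be true for grey to end a margin below blue? With x as constant times hours, the ratio of right-handed to left-handed product climbs by x/(1 − e^(−x)), and racemization shrinks that climb. From blue to grey I estimated this climb, before any shrinking, as a factor of 1.81. The excess drops 2 points per point of right-handed share, so by this estimate blue's share had to reach 1.23 % or more, which is about 0.24 percentage points of right-handed product at 30 h. The last readings of the earlier runs average 1.10 %, with a standard error of 0.58 points. I could therefore give the direction, with grey not above blue, but not whether the gap passed the margin.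

**The forecast.** It went further: blue, with 89 % and 85 %, since “The left substrate is depleted, so the right product's share grows”.

**The result.** The flask gave neither: 98.3 % for blue, 97.9 % for grey.

    coupling partner + free catalyst + right-handed substrate → free catalyst + right-handed product (k = 0.110 M⁻² min⁻¹)
    coupling partner + free catalyst + left-handed substrate → free catalyst + left-handed product (k = 15.6 M⁻² min⁻¹)
    left-handed substrate + racemization catalyst ⇌ right-handed substrate + racemization catalyst, rate k3*[racemization catalyst]*[left-handed substrate] forward; the back reaction follows from the equilibrium constant (k = 0.0734 M⁻¹ min⁻¹)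
    solid reagent ⇌ coupling partner, rate k4*(cs4 - [coupling partner]) while solid is left; crystals form when [coupling partner] > cs4 (solubility = 32.0 mM, k = 0.00445 min⁻¹)
    free catalyst + added ligand ⇌ idle complex (K = 483 M⁻¹, k = 1.37 M⁻¹ min⁻¹)

Blue held 0.167 % right-handed product beside 19.8 % left-handed at 30.0 h, a share of 0.840 %, which is below the 1.23 % that my constant of 0.0165 h⁻¹ had required.

**Second flask.** A neighbour flask is grey with a quarter of the free catalyst, 2.5 × 10⁻⁴ M. Scaling the constant with the free catalyst charged, to 0.00412 h⁻¹, puts this neighbour at blue's x, so I expected 19.5 % left-handed product and blue's excess. The neighbour gave 23.2 % and 98.4 %.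

(The readings were computed for an exercise; noise was put on by code.)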